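Seconds spent beside free partner are what you are buying in this run, so count them before you choose how to charge it.

all flasks: second substrate 0.0100 M; protic impurity 2.50 mM
- ash: starting material 0.050 M; partner 0.0900 M (fed, over 16.0 s); time 20 s; all but partner at the start; partner goes in evenly over 16.0 s, the run ends at 20 s
- oak: starting material 0.050 M (fed, over 16.0 s); partner 0.0900 M; time 20 s; a stirred flask in which starting material is dosed at a steady rate over 16.0 s without added volume, worked up at 20 s
- alder: starting material 0.050 M; partner 0.0900 M; a single well-mixed tank run continuously and read at steady state, 20 s in it on average
- cedar: starting material 0.050 M; partner 0.0900 M; time 20 s; a closed flask charged with all of it at once and left for 20 s

* the set-up with the highest amount of target at the outlet or at the end, in percent of the starting material put in ("none" if the first two lie within 2 percentage points) (ash / oak / alder / cedar / none)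
* amount of target at the outlet or at the end, in percent of the starting material put in, ash
* amount of target at the outlet or at the end, in percent of the starting material put in, oak
* amount of target at the outlet or at the end, in percent of the starting material put in, alder
* amount of target at the outlet or at the end, in percent of the starting material put in, cedar

- in percentages every species weighs as the starting material in it: one side product counts as two
- the stated concentrations are those of everything mixed, before any reaction; amounts are the same in each set-up
- the feed brings no volume worth counting
- run time (ash): 20 s

    starting material + second substrate → cross product (k1 = 2.59 /M/s)
    second substrate + partner → second product (k2 = 0.508 /M/s)
    starting material + partner → target (k3 = 0.262 /M/s)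
    starting material + target → side product (k4 = 0.275 /M/s)
    partner + protic impurity → quenched reagent (k5 = 14.1 /M/s)

I take two quick steps off the books first. In cedar the protic impurity has a half-life of 0.546 s at the partner charge, far shorter than the 29.4 s that starting material needs to go to target at that charge, so I subtract the impurity from the partner and reckon with 0.08750 M of free partner. The second substrate has a half-life of 5.35 s against the starting material charge, shorter than the time for target, but partner takes it too, with a half-life of 15.2 s at the partner charge, so the 20.0% of the starting material that its charge could carry off as cross product is a ceiling, and I write off that ceiling as a deliberately harsh figure.

The remainder I treat as pseudo-first-order in free partner. The contact number, meaning the target rate constant times free partner times the average time starting material spends beside that partner, is 0.459 in cedar. The even feed in ash and oak cuts the average contact to 12.0 s, which gives 0.275. The batch fraction converted is one minus the exponential of minus that number, and the tank's is the number over one plus itself, so I expect 29.4% in cedar, 25.1% in alder and 19.2% in ash and oak. I have left out the side product, whose step has a half-life on target of 50 s in cedar, and that pushes these figures high while the ceiling on cross product pushes them low, so I hold them as rough. My choice for the next run is to charge everything at once, since cedar stands higher than alder by 4.3 percentage points, outside the margin of 2 points.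

The forecast also names cedar, at 27%, with 20.5% for alder, 18.5% for oak and 17% for ash, lower than my figures, on the ground that “Dosing either reagent or running at tank outlet concentrations just loses reaction time”.

The flask gives cedar as best, with 26.7% against 20.6% for alder, 18.5% for oak and 17.6% for ash, the forecast's order. Cedar at 20.0 s still holds 54.2% of its starting material, and its contact number of 0.459 stands below one, so when you repeat the run, watch free partner multiplied by seconds.

Take ash again with 0.36 M of partner: free partner of 0.357 M over 12.0 s makes the contact number 1.12, hence 54.0% of target. The simulated flask gives 52.7%.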